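Set the reagent charge over both substrates together: it stands at 25.0% in dusk and 100% in noon. Call this ratio the reagent ceiling, the fraction of the substrate charge that can become product if each product costs one reagent, which you assume here. In dusk, reagent is thus the limiting reagent.

in all of them: left-handed substrate 0.030 M; right-handed substrate 0.030 M
- blue: reagent 0.060 M; free catalyst 0.20 mM (in portions, 3); temperature −40 °C; run made earlier; portions every 3.0 min
- noon: reagent 0.0600 M; free catalyst 0.30 mM (in portions, 3); at −40 °C until 80 min, from then on at −15 °C; the portions of free catalyst follow each other after 3.0 min, the first at the start; time 4.0 h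
- dusk: reagent 0.0150 M; free catalyst 0.30 mM (in portions, 3); at −40 °C throughout; the portions of free catalyst follow each other after 3.0 min, the first at the start; time 15 h

- blue (time / min: left-handed product / %, right-handed product / %): 6.00: 3.6, 1.0; 15.0: 5.7, 0.2; 30.0: 9.2, 1.9; 50.0: 14.4, 4.3

(each reading ± 1 percentage point)

- free catalyst is single-handed; left-handed substrate and right-handed substrate are mirror images of each other, charged as a racemate, each of them at the stated concentration
- the earlier runs do not show what temperature does; that part of a forecast is a guess
- no earlier run changes the charge of free catalyst; that part of a forecast is a guess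

1. which one finishes higher in share of left-handed product in all that became left-handed product or right-handed product ("neither" within 2 percentage points) (noon / dusk / neither)
2. share of left-handed product in all that became left-handed product or right-handed product, noon
3. share of left-handed product in all that became left-handed product or right-handed product, dusk

Now climb the ladder of times. The first rung is the dosing: the last portion of free catalyst goes in at 6.00 min. The next comes from blue, where between 15.0 min and 50.0 min the two products together grow at a reading of 0.219 h⁻¹ of the charge, which you scale by guess with the catalyst to 0.329 h⁻¹. Blue has one reagent charge, so take both cases for dusk. If the rate ignores reagent, the ceiling is reached in 0.760 h; if it is pseudo-first-order in reagent, the reagent half-life is 2.11 h. Both are shorter than the 15 h of dusk, so you expect dusk to stop at its ceiling. That ceiling lies above the 18.7% read in blue at 50.0 min, where the left-handed share reads 77.0%, so you commit to a dusk share a little below that reading. For noon the same rate gives an estimated 43.9% before warming, below its ceiling, so you expect noon to run on past that conversion and place its share lower, though the effect of warming is a guess.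

The forecast gives dusk, with 58% for noon and 76% for dusk, because in dusk “the reaction stops at modest conversion”. The flask gives dusk, with 54.9% for noon and 72.7% for dusk.

    free catalyst + left-handed substrate ⇌ catalyst intermediate A (K = 45.0 M⁻¹, k = 165 M⁻¹ s⁻¹, Ea = 36.0 kJ mol⁻¹, ΔH = −90.0 kJ mol⁻¹)
    reagent + catalyst intermediate A → free catalyst + left-handed product (k = 1.29 M⁻¹ s⁻¹, Ea = 39.0 kJ mol⁻¹)
    reagent → decomposition product (k = 1.07 × 10⁻⁷ s⁻¹, Ea = 91.0 kJ mol⁻¹)
    reagent + catalyst intermediate B → free catalyst + right-handed product (k = 0.475 M⁻¹ s⁻¹, Ea = 47.0 kJ mol⁻¹)
    free catalyst + right-handed substrate ⇌ catalyst intermediate B (K = 41.0 M⁻¹, k = 33.3 M⁻¹ s⁻¹, Ea = 37.0 kJ mol⁻¹, ΔH = −62.0 kJ mol⁻¹)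
    reagent ⇌ dormant form (K = 3.78, k = 3.20 × 10⁻⁴ s⁻¹, Ea = 76.0 kJ mol⁻¹, ΔH = −26.0 kJ mol⁻¹)
    (constants at −40 °C)

Dusk has not come to rest at 15.0 h: its products stand at 20.8%, below the ceiling, with 2.58% of the reagent free and 0.00212 M as dormant form. By 150 h free reagent stands at 0% and the products at 25.0%, level with the ceiling, while the share is 72.1%. The share in noon goes from 54.9% to 47.4% by 40.0 h.

Take the neighbour of dusk at −25 °C, with all amounts and the time held: the charges are unchanged, so the ceiling is still 25.0%. The computed products in that neighbour reach 23.4% at 15.0 h, yet its share is 49.4%, below the 54.9% of noon, the reverse of the order between dusk and noon.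

Readings and results are simulated with made-up constants; the scatter is artificial.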